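**Plan**
Numbering: C1 is the ketone carbon on the benzene ring and C20 is the chain methyl. Cuts, in order: the three phenol O–H (masked as MOM ethers); the four cis-alkenes C5=C6, C8=C9, C11=C12 and C14=C15 (traced back to alkynes); C6–C7; C13–C14; last C15–C16 and ring–C1.
Enabling feature: C7 is a CH2 held between the C5=C6 and C8=C9 cis-alkenes, a 1,4-diene unit that repeats at C10 and C13. At the alkyne oxidation level C6 becomes an acidic sp C–H and C7 a primary propargylic carbon. C6–C7 can then be made by a geometry-free sp–sp3 substitution that the benzene ring, its doubly ortho-flanked C1 ketone and the free C17–OH do not disturb.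
Forward: C7 alkynol 3 and the symmetrical C7 dibromide 9 give C14 bromide 11. Phloroglucinol and a C6 nitrile give aryl alkynone 16. Union of 11 and 16 gives the complete C26 tetrayne 19, and one hydrogenation and one acid step finish the target. No ring is formed; the benzene ring is bought.
Stereochemistry: C17 (R) is bought with (R)-2-propyloxirane and its C–O bond is never touched. All four Z-alkenes come from one syn semi-hydrogenation of 19.

Key step: step 7

Assumption: (R)-2-propyloxirane is taken as commercial in enantiopure form; the skipped polyynes 9, 11 and 19 are sensitive to air, light and base and are meant to be used directly after chromatography, under argon.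

Step 1
Reactants: 1 (R)-2-propyloxirane; 2 lithium acetylide ethylenediamine complex
Product: 3 (4R)-hept-1-yn-4-ol
Conditions: DMSO, 0 °C to rt; then H2O
Reagents that add atoms: none
Why: Acetylide opening of a terminal epoxide (SN2) takes place at the unsubstituted CH2, so the C–O bond of the stereocentre is not touched and the (R) centre of 1 is carried over unchanged as C17 (R).

Step 2
Reactants: 4 prop-2-yn-1-ol; 5 4-chlorobut-2-yn-1-ol
Product: 8 hepta-2,5-diyne-1,7-diol, via 4-iodobut-2-yn-1-ol 6 (not isolated), via propargyl alcohol copper acetylide 7 (not isolated)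
Conditions: CuI, NaI, K2CO3, DMF, rt, Ar
Reagents that add atoms: none
Why: Copper-mediated coupling of a terminal alkyne with a propargylic halide, helped by in situ Finkelstein exchange of chloride 5 to iodide 6, is the standard entry to skipped diynes, tolerates both free hydroxyl groups and creates no stereocentre.

Step 3
Reactants: 8 hepta-2,5-diyne-1,7-diol
Product: 9 1,7-dibromohepta-2,5-diyne
Conditions: CBr4, PPh3, CH2Cl2, −20 to 0 °C
Reagents that add atoms: carbon tetrabromide, BrC(Br)(Br)Br
Why: The Appel reaction replaces both primary propargylic hydroxyl groups by bromide under neutral conditions, so the base-sensitive doubly propargylic CH2 of the skipped diyne should not isomerise.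

Step 4
Reactants: 3 (4R)-hept-1-yn-4-ol; 9 1,7-dibromohepta-2,5-diyne
Product: 11 (4R)-14-bromotetradeca-6,9,12-triyn-4-ol, via alkynol copper acetylide 10 (not isolated)
Conditions: 9 (3–4 equiv, excess recovered), CuBr, Cs2CO3, DMF, −10 °C to rt, Ar, dark
Reagents that add atoms: none
Why: The same copper-mediated alkyne–propargylic halide coupling forms C13–C14, the excess of the symmetrical dibromide 9 favouring single substitution, the iodide-free copper salt keeping the second terminus a bromide, and the carbonate base leaving the C17–OH and its stereocentre untouched.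

Step 5
Reactants: 12 phloroglucinol (benzene-1,3,5-triol, dried); 13 hex-5-ynenitrile
Product: 15 1-(2,4,6-trihydroxyphenyl)hex-5-yn-1-one, via ketiminium chloride 14 (not isolated)
Conditions: HCl (g), ZnCl2 (cat.), Et2O, 0 °C; then H2O, reflux
Reagents that add atoms: water, O
Why: The Houben–Hoesch reaction acylates the very electron-rich phloroglucinol ring once (the ketiminium salt 14 deactivates the ring and precipitates) and hydrolysis gives the aryl ketone, while an unactivated terminal alkyne should not add HCl in cold ether.

Step 6
Reactants: 15 1-(2,4,6-trihydroxyphenyl)hex-5-yn-1-one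
Product: 16 1-[2,4,6-tris(methoxymethoxy)phenyl]hex-5-yn-1-one
Conditions: NaH (3.3 equiv), MOMCl (3.6 equiv), DMF, 0 °C to rt
Reagents that add atoms: chloromethyl methyl ether (MOMCl), COCCl
Why: Williamson-type O-alkylation of the three phenoxides with MOMCl masks all acidic O–H groups for the carbonate-mediated union, the stoichiometric amount of NaH ionising only the phenols and not the alkyne C–H or the α-CH2.

Step 7
Reactants: 11 (4R)-14-bromotetradeca-6,9,12-triyn-4-ol; 16 1-[2,4,6-tris(methoxymethoxy)phenyl]hex-5-yn-1-one
Product: 19 (17R)-17-hydroxy-1-[2,4,6-tris(methoxymethoxy)phenyl]icosa-5,8,11,14-tetrayn-1-one, via triynyl iodide 17 (not isolated), via aryl ketone copper acetylide 18 (not isolated)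
Conditions: CuI, NaI, Cs2CO3, DMF, 0 °C to rt, Ar, dark
Reagents that add atoms: none
Why: Cs2CO3 and CuI turn the acidic sp C6–H of 16 into the monovalent copper acetylide 18, NaI turns bromide 11 into the more reactive iodide 17, and 18 then displaces iodide at the primary propargylic carbon C7 (formally oxidative addition to trivalent copper and reductive elimination), which returns CuI. The closest known reaction type is the copper-mediated coupling of terminal alkynes with propargylic halides under carbonate/iodide conditions, the standard way to skipped diynes, triynes and tetraynes of the polyunsaturated fatty acid class. No ring is closed and no stereocentre is formed; C17 lies ten bonds from the reacting carbon and keeps its (R) configuration. The step needs attack at C7 and not at C9 (SN2′, allene), alkylation at carbon and not at oxygen, and no base-induced shift of the doubly propargylic CH2 groups: the unhindered primary C7 and the soft acetylide secure the first, the three MOM ethers and the non-ionised C17–OH the second, and the weak carbonate base at or below room temperature the third, while the C1 ketone is shielded by its two ortho substituents. Because sp carbons carry no geometry and a propargylic carbon cannot scramble through a π-allyl intermediate as a vinyl–allyl coupling could, this one bond formation completes the whole C26 skeleton with all four unsaturations fixed in their 1,4-positions, so that the four Z-alkene problems collapse into the single hydrogenation of step 8.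

Step 8
Reactants: 19 (17R)-17-hydroxy-1-[2,4,6-tris(methoxymethoxy)phenyl]icosa-5,8,11,14-tetrayn-1-one
Product: 20 (5Z,8Z,11Z,14Z,17R)-17-hydroxy-1-[2,4,6-tris(methoxymethoxy)phenyl]icosa-5,8,11,14-tetraen-1-one
Conditions: H2 (1 atm, stopped after uptake of 4 equiv), Pd/CaCO3 poisoned with Pb(OAc)2, quinoline, EtOAc, 0 °C to rt
Reagents that add atoms: none
Why: Lindlar semi-hydrogenation delivers both hydrogen atoms to the same face of each adsorbed alkyne, which sets C5=C6, C8=C9, C11=C12 and C14=C15 all as Z in one operation, while lead and quinoline hold back adsorption of the alkenes and the ketone, MOM ethers and C17 carbinol are inert.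

Step 9
Reactants: 20 (5Z,8Z,11Z,14Z,17R)-17-hydroxy-1-[2,4,6-tris(methoxymethoxy)phenyl]icosa-5,8,11,14-tetraen-1-one
Product: 21 (5Z,8Z,11Z,14Z,17R)-17-hydroxy-1-(2,4,6-trihydroxyphenyl)icosa-5,8,11,14-tetraen-1-one
Conditions: HCl (3 M aq), MeOH (degassed), 45 °C, Ar
Reagents that add atoms: none
Why: Acid-catalysed acetal exchange cleaves the three aryl MOM ethers, methanol carrying the formaldehyde unit away as its dimethyl acetal so that it cannot bridge phloroglucinol rings, and methylene-interrupted cis-polyenes and the C17 carbinol tolerate warm methanolic HCl as in fatty acid methyl ester preparation.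

**Compound list**
1 | (R)-2-propyloxirane | CCC[C@@H]1CO1 | starting material
2 | lithium acetylide ethylenediamine complex | [Li]C#C.NCCN | starting material
3 | (4R)-hept-1-yn-4-ol | CCC[C@@H](O)CC#C | intermediate
4 | prop-2-yn-1-ol | C#CCO | starting material
5 | 4-chlorobut-2-yn-1-ol | OCC#CCCl | starting material
6 | 4-iodobut-2-yn-1-ol (formed in the flask) | OCC#CCI | intermediate
7 | (3-hydroxyprop-1-yn-1-yl)copper (formed in the flask) | OCC#C[Cu] | intermediate
8 | hepta-2,5-diyne-1,7-diol | OCC#CCC#CCO | intermediate
9 | 1,7-dibromohepta-2,5-diyne | BrCC#CCC#CCBr | intermediate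
10 | [(4R)-4-hydroxyhept-1-yn-1-yl]copper (formed in the flask) | CCC[C@@H](O)CC#C[Cu] | intermediate
11 | (4R)-14-bromotetradeca-6,9,12-triyn-4-ol | CCC[C@@H](O)CC#CCC#CCC#CCBr | intermediate
12 | phloroglucinol (benzene-1,3,5-triol) | Oc1cc(O)cc(O)c1 | starting material
13 | hex-5-ynenitrile | C#CCCCC#N | starting material
14 | 1-(2,4,6-trihydroxyphenyl)hex-5-yn-1-iminium chloride (formed in the flask) | C#CCCCC(=[NH2+])c1c(O)cc(O)cc1O.[Cl-] | intermediate
15 | 1-(2,4,6-trihydroxyphenyl)hex-5-yn-1-one | C#CCCCC(=O)c1c(O)cc(O)cc1O | intermediate
16 | 1-[2,4,6-tris(methoxymethoxy)phenyl]hex-5-yn-1-one | C#CCCCC(=O)c1c(OCOC)cc(OCOC)cc1OCOC | intermediate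
17 | (4R)-14-iodotetradeca-6,9,12-triyn-4-ol (formed in the flask) | CCC[C@@H](O)CC#CCC#CCC#CCI | intermediate
18 | {6-oxo-6-[2,4,6-tris(methoxymethoxy)phenyl]hex-1-yn-1-yl}copper (formed in the flask) | [Cu]C#CCCCC(=O)c1c(OCOC)cc(OCOC)cc1OCOC | intermediate
19 | (17R)-17-hydroxy-1-[2,4,6-tris(methoxymethoxy)phenyl]icosa-5,8,11,14-tetrayn-1-one | CCC[C@@H](O)CC#CCC#CCC#CCC#CCCCC(=O)c1c(OCOC)cc(OCOC)cc1OCOC | intermediate
20 | (5Z,8Z,11Z,14Z,17R)-17-hydroxy-1-[2,4,6-tris(methoxymethoxy)phenyl]icosa-5,8,11,14-tetraen-1-one | CCC[C@@H](O)C/C=C\C/C=C\C/C=C\C/C=C\CCCC(=O)c1c(OCOC)cc(OCOC)cc1OCOC | intermediate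
21 | (5Z,8Z,11Z,14Z,17R)-17-hydroxy-1-(2,4,6-trihydroxyphenyl)icosa-5,8,11,14-tetraen-1-one | CCC[C@@H](O)C/C=C\C/C=C\C/C=C\C/C=C\CCCC(=O)c1c(O)cc(O)cc1O | target

Total step count: 9. Longest linear sequence: 6 steps (steps 2, 3, 4, 7, 8, 9).

**Steps most likely to fail**

Step 4 (single substitution of the dibromide). The bromide that forms may compete with 9 for the acetylide, so that both termini are substituted. Dibromide 9 may also decay by base-induced isomerisation while it is present in excess. The fallback moves the statistical event to the cheap diol. It sets out from 8 and 3 and comes back to the route at 11.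
- Diol 8 is treated with one equivalent of CBr4/PPh3 to give 7-bromohepta-2,5-diyn-1-ol F1, which differs strongly in polarity from 8 and 9 and should be easy to separate.
- Bromide F1 is then coupled one to one with 3 under the conditions of step 4 (CuBr, Cs2CO3, DMF) to give (11R)-tetradeca-2,5,8-triyne-1,11-diol F2.
- The primary propargylic hydroxyl group of F2 is brominated selectively (CBr4, PPh3, one equivalent, −40 °C). The hindered secondary carbinol should react much more slowly, and the product is 11.

Step 8 (fourfold semi-hydrogenation). Hydrogen uptake may not stop cleanly, so alkenes already formed could be reduced further while the last alkyne is still present. Some cis-to-trans isomerisation on palladium is also possible, and the resulting mixture would be hard to separate at this size. The fallback divides the reduction into a threefold and a single one and makes the C6–C7 union at the alkene level. It sets out from 3, 8 and 16, follows the fallback of step 4 as far as the triynediol F2, and comes back to the route at 20.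
- Diol F2 is small, polar and free of the aryl ketone. It is hydrogenated (H2, Pd/CaCO3 poisoned with Pb(OAc)2, quinoline) to (2Z,5Z,8Z,11R)-tetradeca-2,5,8-triene-1,11-diol F3, which can be purified over AgNO3-impregnated silica.
- Selective Appel bromination of the primary allylic hydroxyl group gives (4R,6Z,9Z,12Z)-14-bromotetradeca-6,9,12-trien-4-ol F4.
- Copper-mediated terminal alkyne–allylic bromide coupling of F4 with 16 (CuI, Cs2CO3, DMF; SN2 at C7 with the Z-alkenes retained) gives (8Z,11Z,14Z,17R)-17-hydroxy-1-[2,4,6-tris(methoxymethoxy)phenyl]icosa-8,11,14-trien-5-yn-1-one F5.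
- Semi-hydrogenation of the one remaining alkyne leads to 20.

Step 5 (Houben–Hoesch acylation). HCl may add to the terminal alkyne, the nitrile may be taken up at a phenol oxygen in place of the ring carbon, or the ketiminium salt may fail to separate. The fallback reverses the polarity, uses the ring as a carbanion and protects first. It sets out from 12 and comes back to the route at 16, so it also replaces step 6.
- Phloroglucinol 12 is converted (NaH, MOMCl, DMF) into 1,3,5-tris(methoxymethoxy)benzene F6.
- Directed ortho-lithiation between two MOM ethers (n-BuLi, THF, 0 °C) gives 2,4,6-tris(methoxymethoxy)phenyllithium F7.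
- Transmetallation with MgBr2·OEt2 gives the less basic 2,4,6-tris(methoxymethoxy)phenylmagnesium bromide F8.
- Grignard reagent F8 is added to N-methoxy-N-methylhex-5-ynamide F9, which is made from commercial hex-5-ynoic acid, 1,1′-carbonyldiimidazole and MeNHOMe·HCl. The stable chelated adduct of this Weinreb ketone synthesis prevents a second addition, and an aryl Grignard reagent should add faster than it deprotonates the alkyne. Work-up gives 16.

**Further compounds**
F1 | step 4 | 7-bromohepta-2,5-diyn-1-ol | OCC#CCC#CCBr
F2 | step 4 | (11R)-tetradeca-2,5,8-triyne-1,11-diol | CCC[C@@H](O)CC#CCC#CCC#CCO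
F3 | step 8 | (2Z,5Z,8Z,11R)-tetradeca-2,5,8-triene-1,11-diol | CCC[C@@H](O)C/C=C\C/C=C\C/C=C\CO
F4 | step 8 | (4R,6Z,9Z,12Z)-14-bromotetradeca-6,9,12-trien-4-ol | CCC[C@@H](O)C/C=C\C/C=C\C/C=C\CBr
F5 | step 8 | (8Z,11Z,14Z,17R)-17-hydroxy-1-[2,4,6-tris(methoxymethoxy)phenyl]icosa-8,11,14-trien-5-yn-1-one | CCC[C@@H](O)C/C=C\C/C=C\C/C=C\CC#CCCCC(=O)c1c(OCOC)cc(OCOC)cc1OCOC
F6 | step 5 | 1,3,5-tris(methoxymethoxy)benzene | COCOc1cc(OCOC)cc(OCOC)c1
F7 | step 5 | 2,4,6-tris(methoxymethoxy)phenyllithium | [Li]c1c(OCOC)cc(OCOC)cc1OCOC
F8 | step 5 | 2,4,6-tris(methoxymethoxy)phenylmagnesium bromide | Br[Mg]c1c(OCOC)cc(OCOC)cc1OCOC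
F9 | step 5 | N-methoxy-N-methylhex-5-ynamide | C#CCCCC(=O)N(C)OC
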